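**Quick number.** If you want one number per flask, work with what is left, not with what is made.

in all of them: substrate 0.40 M
- beta: partner 1.1 equiv; precatalyst 0.032 mol%; run made earlier
- delta: partner 1.1 equiv; precatalyst 0.048 mol%; run made earlier
- east: partner 1.10 equiv; precatalyst 0.05 mol%; time 40 h
- south-east: partner 1.10 equiv; precatalyst 0.08 mol%; time 20 h

| run | time / h | target / % |
|---|---|---|
| beta | 4.00 | 2.7 |
| beta | 10.0 | 9.8 |
| beta | 20.0 | 22.5 |
| beta | 30.0 | 33.1 |
| delta | 8.00 | 10.8 |
| delta | 15.0 | 22.7 |
| delta | 20.0 | 31.0 |
| delta | 30.0 | 43.5 |

(readings scatter by 0.3 percentage points)

1. which of the two ends with the higher amount of target, in percent of the substrate charged ("neither" if they lie within 2 percentage points) (east / south-east / neither)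
2. target at the end, in percent of the substrate charged, east
3. target at the end, in percent of the substrate charged, south-east

**Our clock.** We turn each target reading into substrate left and partner left, taking one of each per target as our working assumption. The logarithm of their ratio, over the starting ratio and divided by the partner's excess in equivalents, is our clock, the integrated second-order form. In delta it stands at 0.263 after 15.0 h and at 0.677 after 30.0 h. So the clock rate, its rise per hour at delta's loading, reads 0.0275 h⁻¹. Drawn back, that line reaches zero at 5.43 h, the induction period as these two readings give it.

We scale the rate with loading and keep the lag. Beta then gets a clock of 0.451 at 30.0 h, which means 33.7% target, against a reading of 33.1% that the line never used.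

**Our number.** East gets a clock of 0.992, so 53.4%. South-east gets 0.669, so 43.2%.

**Your forecast.** It says east, with 53% for east and 44% for south-east, since “East has the larger loading-time product”. Our south-east lies 0.8 percentage points lower than yours.

**The flasks.** East ends at 53.4% and south-east at 43.5%, so east ends higher, as forecast.

    substrate + free catalyst → catalyst intermediate A (k = 360 L mol⁻¹ h⁻¹)
    catalyst intermediate A ⇌ catalyst intermediate B (K = 7.00, k = 280 h⁻¹)
    partner + catalyst intermediate B → catalyst intermediate C (k = 320 L mol⁻¹ h⁻¹)
    catalyst intermediate C → free catalyst + target (k = 4900 h⁻¹)
    partner + target ⇌ idle adduct, settled at all times (K = 36.0 L mol⁻¹)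
    partner + precatalyst → free catalyst + spent reagent (k = 0.520 L mol⁻¹ h⁻¹)

**Richer neighbour.** A neighbour of south-east holds 0.32 mol% of precatalyst for the same 20 h. The same rate and lag give it a clock of 2.67, so 77.1% target. That neighbour holds 73.0%, which is 4.1 points less than reckoned. At that time 22.3% of its catalyst charge is still precatalyst, and its free partner stands at 4.79% of its own charge.

The data were computed on assumed constants.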